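## Retrosynthetic overview

1. The spiro-phthalide is made last, by convex-face addition of a 2-(methoxycarbonyl)phenyl Grignard reagent to the cyclobutanone carbonyl (C3') of ketone 17, followed by lactonisation.
2. Ketone 17 comes from amide 14 by an intramolecular keteniminium–alkene [2+2]: the C7–C6 and C3'–C8' bonds form together, closing the cyclohexene and the cyclobutanone in one operation and setting C6, C7 and C8'.
3. Amide 14 comes from 3,4-dibromofuran-2(5H)-one by three C–C bond formations on the intact butenolide: C4 Negishi coupling, C5 vinylogous aldol condensation, C3 Reformatsky–Negishi coupling.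
4. Ring order: butenolide (bought) → cyclohexene + cyclobutanone (together) → phthalide lactone.

Assumption: the steric model in step 6 is taken to predict that the (2S,5S) auxiliary gives the (6S,7R,8'R) ketone; if experiment shows the opposite sense, the (2R,5R) amine is used with nothing else changed.

Locants used for the tricyclic compounds: C1 (butenolide C=O), O2, C3 (butylidene-bearing carbon), C3a, C4, C5, C6, C7, C7a for the tetrahydroisobenzofuranone part; C3' is the cyclobutane carbon on C7 (ketone, later spiro carbon); C8' is the propyl-bearing cyclobutane carbon on C6.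

## Route

Step 1
Reactants: 1 (Z)-hept-3-en-1-ol
Product: 2 (Z)-1-iodohept-3-ene
Conditions: PPh3, I2, imidazole, CH2Cl2, 0 °C to rt
Reagents that add atoms: iodine, II
Why: Appel-type iodination replaces the primary hydroxyl by SN2 without touching the remote Z-alkene; no stereocentre is involved.

Step 2
Reactants: 2 (Z)-1-iodohept-3-ene; 3 3,4-dibromofuran-2(5H)-one
Product: 5 3-bromo-4-[(Z)-hept-3-en-1-yl]furan-2(5H)-one, via alkylzinc iodide 4 (not isolated)
Conditions: Zn dust, LiCl, THF, 30 °C; then 3, PdCl2(dppf) (3 mol%), THF, 0 °C to rt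
Reagents that add atoms: none
Why: Zinc insertion followed by Negishi coupling, in which zerovalent palladium inserts faster into the β C4–Br bond of the unsaturated lactone than into the α C3–Br bond (the site selectivity known for Suzuki and Stille couplings of this dibromide); no stereocentre is formed and the Z-alkene is untouched.

Step 3
Reactants: 5 3-bromo-4-[(Z)-hept-3-en-1-yl]furan-2(5H)-one; 6 butanal
Product: 9 (5Z)-3-bromo-5-butylidene-4-[(Z)-hept-3-en-1-yl]furan-2(5H)-one, via silyloxyfuran 7 (not isolated), via silyl aldol adduct 8 (not isolated)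
Conditions: TBSOTf, i-Pr2NEt, CH2Cl2, 0 °C; butanal, −78 °C to rt; then DBU, rt
Reagents that add atoms: none
Why: Vinylogous Mukaiyama aldol addition of the 2-silyloxyfuran at C5 and E1cB loss of silanol give the ylidene, and the Z geometry (propyl syn to the ring oxygen) is the thermodynamic outcome because the E isomer suffers allylic strain with the C4 chain.

Step 4
Reactants: 10 bromoacetyl bromide; 11 (2S,5S)-2,5-dimethylpyrrolidine
Product: 12 2-bromo-1-[(2S,5S)-2,5-dimethylpyrrolidin-1-yl]ethan-1-one
Conditions: Et3N, CH2Cl2, −78 °C to 0 °C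
Reagents that add atoms: none
Why: N-acylation by the acyl bromide is far faster than N-alkylation at low temperature, and the auxiliary stereocentres are not touched.

Step 5
Reactants: 9 (5Z)-3-bromo-5-butylidene-4-[(Z)-hept-3-en-1-yl]furan-2(5H)-one; 12 2-bromo-1-[(2S,5S)-2,5-dimethylpyrrolidin-1-yl]ethan-1-one
Product: 14 2-{(5Z)-5-butylidene-4-[(Z)-hept-3-en-1-yl]-2-oxo-2,5-dihydrofuran-3-yl}-1-[(2S,5S)-2,5-dimethylpyrrolidin-1-yl]ethan-1-one, via zinc amide enolate 13 (not isolated)
Conditions: 12, Zn dust (TMSCl-activated), THF, rt; then 9, Pd(dba)2 (5 mol%), P(t-Bu)3 (5 mol%), THF, rt to 45 °C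
Reagents that add atoms: none
Why: Reformatsky reagent formation followed by palladium-catalysed Negishi-type coupling of the zinc amide enolate with the alkenyl bromide (the known coupling of zinc amide enolates with sp2 bromides), the mild zinc enolate sparing the enol lactone; no stereocentre is formed.

Step 6
Reactants: 14 2-{(5Z)-5-butylidene-4-[(Z)-hept-3-en-1-yl]-2-oxo-2,5-dihydrofuran-3-yl}-1-[(2S,5S)-2,5-dimethylpyrrolidin-1-yl]ethan-1-one
Product: 17 cis-fused tricyclic cyclobutanone (3Z,6S,7R,8'R), via keteniminium triflate 15 (not isolated), via cyclobutaniminium triflate 16 (not isolated)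
Conditions: Tf2O (1.2 equiv), 2,6-di-tert-butyl-4-methylpyridine (1.5 equiv), ClCH2CH2Cl (0.01 M), −20 °C then 80 °C; then aq NaHCO3, CH2Cl2, rt
Reagents that add atoms: water, O
Why: The keteniminium made by amide activation and α-deprotonation adds across the tethered Z-alkene in a concerted asynchronous thermal [2+2] (Ghosez intramolecular keteniminium–olefin cycloaddition) that closes the cyclohexene (C7–C6) and the cyclobutane (C3'–C8') together, the Z geometry placing C5 and propyl cis on C6–C8', the four-atom tether enforcing the cis ring fusion at C6–C7, and the C2-symmetric (2S,5S)-pyrrolidine (no keteniminium E/Z isomers, one approach quadrant blocked by a methyl group) directing bond formation to one face of C7 and so fixing the absolute configuration of all three centres before hydrolysis releases the ketone and the auxiliary.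

Step 7
Reactants: 17 cis-fused tricyclic cyclobutanone (3Z,6S,7R,8'R); 18 methyl 2-iodobenzoate
Product: 21 target spiro-phthalide (3Z,6S,7R,3'R,8'R), via aryl Grignard 19 (not isolated), via magnesium alkoxide 20 (not isolated)
Conditions: 18, i-PrMgCl·LiCl, THF, −40 °C; then LaCl3·2LiCl, 17, −78 °C to 0 °C; aq NH4Cl
Reagents that add atoms: none
Why: Iodine–magnesium exchange gives the ester-bearing aryl Grignard, which (with LaCl3·2LiCl suppressing enolisation at C8') adds to the strained cyclobutanone from the convex face opposite to the cis-disposed propyl group and six-membered ring, so that aryl ends trans and oxygen cis to propyl at C3', and the alkoxide then closes onto the ortho ester to give the spiro-phthalide (1,2-addition/lactonisation).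

## Compound list

1 | (Z)-hept-3-en-1-ol | CCC/C=C\CCO | starting material
2 | (Z)-1-iodohept-3-ene | CCC/C=C\CCI | intermediate
3 | 3,4-dibromofuran-2(5H)-one | O=C1OCC(Br)=C1Br | starting material
4 | [(Z)-hept-3-en-1-yl]zinc iodide | CCC/C=C\CC[Zn]I | intermediate
5 | 3-bromo-4-[(Z)-hept-3-en-1-yl]furan-2(5H)-one | CCC/C=C\CCC1=C(Br)C(=O)OC1 | intermediate
6 | butanal | CCCC=O | starting material
7 | 3-bromo-2-(tert-butyldimethylsilyloxy)-4-[(Z)-hept-3-en-1-yl]furan | CCC/C=C\CCc1coc(O[Si](C)(C)C(C)(C)C)c1Br | intermediate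
8 | 3-bromo-5-[1-(tert-butyldimethylsilyloxy)butyl]-4-[(Z)-hept-3-en-1-yl]furan-2(5H)-one (diastereomer mixture) | CCC/C=C\CCC1=C(Br)C(=O)OC1C(CCC)O[Si](C)(C)C(C)(C)C | intermediate
9 | (5Z)-3-bromo-5-butylidene-4-[(Z)-hept-3-en-1-yl]furan-2(5H)-one | CCC/C=C1\OC(=O)C(Br)=C1CC/C=C\CCC | intermediate
10 | bromoacetyl bromide | BrCC(Br)=O | starting material
11 | (2S,5S)-2,5-dimethylpyrrolidine | C[C@H]1CC[C@H](C)N1 | starting material
12 | 2-bromo-1-[(2S,5S)-2,5-dimethylpyrrolidin-1-yl]ethan-1-one | BrCC(=O)N1[C@@H](C)CC[C@@H]1C | intermediate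
13 | bromo{2-[(2S,5S)-2,5-dimethylpyrrolidin-1-yl]-2-oxoethyl}zinc | Br[Zn]CC(=O)N1[C@@H](C)CC[C@@H]1C | intermediate
14 | 2-{(5Z)-5-butylidene-4-[(Z)-hept-3-en-1-yl]-2-oxo-2,5-dihydrofuran-3-yl}-1-[(2S,5S)-2,5-dimethylpyrrolidin-1-yl]ethan-1-one | CCC/C=C1\OC(=O)C(CC(=O)N2[C@@H](C)CC[C@@H]2C)=C1CC/C=C\CCC | intermediate
15 | (2S,5S)-1-(2-{(5Z)-5-butylidene-4-[(Z)-hept-3-en-1-yl]-2-oxo-2,5-dihydrofuran-3-yl}ethenylidene)-2,5-dimethylpyrrolidin-1-ium triflate (keteniminium salt, C7H=C3'=N+) | CCC/C=C1\OC(=O)C(C=C=[N+]2[C@@H](C)CC[C@@H]2C)=C1CC/C=C\CCC.[O-]S(=O)(=O)C(F)(F)F | intermediate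
16 | cyclobutaniminium triflate: compound 17 with C3'=N+ of the (2S,5S)-2,5-dimethylpyrrolidinium unit in place of C3'=O; (3Z,6S,7R,8'R) | CCC/C=C1\OC(=O)C2=C1CC[C@H]1[C@@H](CCC)C(=[N+]3[C@@H](C)CC[C@@H]3C)[C@@H]21.[O-]S(=O)(=O)C(F)(F)F | intermediate
17 | (3Z,6S,7R,8'R)-3-butylidene-4,5,6,7-tetrahydroisobenzofuran-1(3H)-one bridged from C7 to C6 by –C3'(=O)–C8'H(n-Pr)–: cis-fused cyclobutanone, H-6, H-7 and H-8' on one face, propyl cis to C5 and C7a | CCC/C=C1\OC(=O)C2=C1CC[C@H]1[C@@H](CCC)C(=O)[C@@H]21 | intermediate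
18 | methyl 2-iodobenzoate | COC(=O)c1ccccc1I | starting material
19 | [2-(methoxycarbonyl)phenyl]magnesium chloride (LiCl complex) | COC(=O)c1ccccc1[Mg]Cl | intermediate
20 | chloromagnesium alkoxide: compound 17 with C3' carrying OMgCl (cis to propyl) and 2-(methoxycarbonyl)phenyl (trans to propyl); (3Z,6S,7R,3'R,8'R) | CCC/C=C1\OC(=O)C2=C1CC[C@H]1[C@@H](CCC)[C@](O[Mg]Cl)(c3ccccc3C(=O)OC)[C@@H]21 | intermediate
21 | CNP0248594.2: (3Z,6S,7R,3'R,8'R) spiro-phthalide; C3' is C3 of an isobenzofuran-1(3H)-one whose ring oxygen is cis to propyl, C5 and C7a and whose benzo ring is trans to them; H-6, H-7 and H-8' on one face | CCC/C=C1\OC(=O)C2=C1CC[C@H]1[C@@H](CCC)[C@@]3(OC(=O)c4ccccc43)[C@@H]21 | target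

## Count and risks

Total step count: 7. Longest linear sequence: 6 (steps 1, 2, 3, 5, 6, 7); step 4 is a one-step side branch.

**Step 6 (most likely to fail).** The butenolide carbonyl oxygen can trap the activated amide or the keteniminium. The crossed adduct or the C8' epimer (via iminium–enamine equilibration) may form. The facial bias of the auxiliary on this conjugated keteniminium is untested and may need upgrading by crystallisation. The fallback sets out from 9 and replaces the chiral keteniminium by a neutral vinylketene. Palladium-catalysed coupling of 9 with the Reformatsky reagent of tert-butyl bromoacetate gives tert-butyl 2-{(5Z)-5-butylidene-4-[(Z)-hept-3-en-1-yl]-2-oxo-2,5-dihydrofuran-3-yl}acetate F1. TFA in CH2Cl2 gives 2-{(5Z)-5-butylidene-4-[(Z)-hept-3-en-1-yl]-2-oxo-2,5-dihydrofuran-3-yl}acetic acid F2. TsCl and Et3N in refluxing toluene at high dilution generate (5Z)-5-butylidene-4-[(Z)-hept-3-en-1-yl]-3-(2-oxoethenyl)furan-2(5H)-one F3, which is not isolated and closes by the same stereospecific thermal [2+2] to the racemic cis-fused cyclobutanone F4. Preparative chiral HPLC of F4 returns the route to 17.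

**Step 5.** The hindered tetrasubstituted α-bromobutenolide may couple slowly, and the zinc enolate may add 1,6 to the ylidene. The fallback sets out from 5 and installs the acetamide arm before the ylidene exists. Coupling of 5 with zinc enolate 13 (Pd(dba)2, P(t-Bu)3) gives 1-[(2S,5S)-2,5-dimethylpyrrolidin-1-yl]-2-{4-[(Z)-hept-3-en-1-yl]-2-oxo-2,5-dihydrofuran-3-yl}ethan-1-one F5. Vinylogous aldol condensation of F5 with butanal 6 (TBSOTf, i-Pr2NEt, then DBU) then returns the route to 14.

**Step 7.** The ester-bearing Grignard may enolise the ketone (epimerising C8') or attack the enol lactone. The fallback sets out from 17, uses a non-basic organocerium without an ester, and builds the lactone carbonyl by oxidation. The reagent from 2-bromobenzyl alcohol, n-BuLi (2 equiv) and CeCl3 in THF at −78 °C adds from the convex face to give the (3Z,6S,7R,3'R,8'R) diol in which C3' carries OH (cis to propyl) and 2-(hydroxymethyl)phenyl F6. TEMPO with PhI(OAc)2 oxidises the benzylic alcohol and the resulting lactol to the phthalide, returning the route to 21.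

## Further compounds

F1 | step 6 | tert-butyl 2-{(5Z)-5-butylidene-4-[(Z)-hept-3-en-1-yl]-2-oxo-2,5-dihydrofuran-3-yl}acetate | CCC/C=C1\OC(=O)C(CC(=O)OC(C)(C)C)=C1CC/C=C\CCC
F2 | step 6 | 2-{(5Z)-5-butylidene-4-[(Z)-hept-3-en-1-yl]-2-oxo-2,5-dihydrofuran-3-yl}acetic acid | CCC/C=C1\OC(=O)C(CC(=O)O)=C1CC/C=C\CCC
F3 | step 6 | (5Z)-5-butylidene-4-[(Z)-hept-3-en-1-yl]-3-(2-oxoethenyl)furan-2(5H)-one (vinylketene, not isolated) | CCC/C=C1\OC(=O)C(C=C=O)=C1CC/C=C\CCC
F4 | step 6 | racemic cis-fused cyclobutanone (17 and its enantiomer, 1:1) | CCC/C=C1\OC(=O)C2=C1CC[C@H]1[C@@H](CCC)C(=O)[C@@H]21.CCC/C=C1\OC(=O)C2=C1CC[C@@H]1[C@H](CCC)C(=O)[C@H]21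
F5 | step 5 | 1-[(2S,5S)-2,5-dimethylpyrrolidin-1-yl]-2-{4-[(Z)-hept-3-en-1-yl]-2-oxo-2,5-dihydrofuran-3-yl}ethan-1-one | CCC/C=C\CCC1=C(CC(=O)N2[C@@H](C)CC[C@@H]2C)C(=O)OC1
F6 | step 7 | (3Z,6S,7R,3'R,8'R) diol: compound 17 with C3' carrying OH (cis to propyl) and 2-(hydroxymethyl)phenyl (trans to propyl) | CCC/C=C1\OC(=O)C2=C1CC[C@H]1[C@@H](CCC)[C@](O)(c3ccccc3CO)[C@@H]21
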